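**Retrosynthetic overview**
1. Target ⇒ (MnO2 oxidation, desilylation, ester reduction) ⇒ C13–C14 B-alkyl Suzuki union of a C1–C13 vinylcyclohexane core with a C14–C24 (E)-iodoalkenyl tetrahydrofuran.
2. Core ⇒ bridged γ-lactone (iodolactonisation sets C10) ⇒ cyclohexene acid from a boat Ireland–Claisen ring contraction of a 6-dienyl δ-lactone (key step: C6–C11 bond, C6 and quaternary C11 both set from the single carbinol C9).
3. Both tetrasubstituted alkenes (C10=C11 feeding the Claisen; C7=C2 that becomes the Z-enal) ⇒ two copper-catalysed anti-carbomagnesiations of propargylic alcohols, starting from but-2-yn-1-ol.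
4. Tetrahydrofuran fragment ⇒ geranylbarium/ynal adduct, hydroxyl-directed epoxidation, Mitsunobu inversion, 5-endo epoxide opening; vinyl iodide by carboalumination.
5. Ring order: δ-lactone (temporary) → carbocycle (Claisen) → bridged γ-lactone (temporary, opened by Wittig); the tetrahydrofuran is closed separately and joined last.

Assumption: locants such as C6 or C11 are iridal locants (C1 = CHO carbon, C2 its α-carbon, ring = C6–C11, hydroxypropyl = C3–C5, side chain = C12–C24, ring oxygen on C16 and C19); a named catalyst antipode is the one expected from the usual sense of induction and is replaced by its mirror image if the measured sense is opposite.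

**Route**

Step 1
Reactants: 1 but-2-yn-1-ol
Product: 3 (2Z)-3-iodo-2-methylbut-2-en-1-ol, via oxamagnesole chelate 2 (not isolated)
Conditions: MeMgBr (3 equiv), CuI (10 mol%), THF, 0 °C to reflux; then I2, −78 to 0 °C
Reagents that add atoms: methylmagnesium bromide C[Mg]Br; iodine (I2) II
Why: Copper-catalysed anti-carbomagnesiation of a propargylic alcohol (Duboudin reaction) delivers methyl to C10 and magnesium to C11 inside a five-membered chelate, so iodinolysis gives the tetrasubstituted iodide with CH2OH cis to iodine.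

Step 2
Reactants: 3 (2Z)-3-iodo-2-methylbut-2-en-1-ol
Product: 4 (2Z)-2,3-dimethylpenta-2,4-dien-1-ol
Conditions: vinylboronic acid pinacol ester (1.3 equiv), Pd(PPh3)4 (5 mol%), Cs2CO3 (2 equiv), THF/H2O, 60 °C
Reagents that add atoms: vinylboronic acid pinacol ester C=CB1OC(C)(C)C(C)(C)O1
Why: Suzuki–Miyaura coupling of the alkenyl iodide proceeds with retention, placing the vinyl group (future C12=C13) cis to CH2OH.

Step 3
Reactants: 4 (2Z)-2,3-dimethylpenta-2,4-dien-1-ol
Product: 5 (2Z)-2,3-dimethylpenta-2,4-dienal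
Conditions: MnO2 (15 equiv), CH2Cl2, 20 °C, dark
Reagents that add atoms: none
Why: MnO2 oxidation is selective for allylic alcohols and neutral, so the Z-dienal forms without isomerisation.

Step 4
Reactants: 5 (2Z)-2,3-dimethylpenta-2,4-dienal
Product: 6 (4S,5Z)-5,6-dimethylocta-5,7-dien-1-yn-4-ol
Conditions: allenylboronic acid pinacol ester (1.5 equiv), (S)-TRIP (5 mol%), 4 Å sieves, toluene, −20 °C
Reagents that add atoms: allenylboronic acid pinacol ester C=C=CB1OC(C)(C)C(C)(C)O1
Why: Chiral phosphoric acid-catalysed propargylboration through a closed six-membered SE2' transition state sets the C9 carbinol (S) by catalyst control.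

Step 5
Reactants: 6 (4S,5Z)-5,6-dimethylocta-5,7-dien-1-yn-4-ol
Product: 8 (5S,6Z)-6,7-dimethylnona-6,8-dien-2-yne-1,5-diol, via magnesium acetylide 7 (not isolated)
Conditions: EtMgBr (2.3 equiv), THF, 0 to 45 °C; then (CH2O)n, 45 °C
Reagents that add atoms: formaldehyde (as paraformaldehyde) C=O
Why: Alkynyl Grignard hydroxymethylation installs C1 as the propargylic alcohol that directs the next carbometalation.

Step 6
Reactants: 8 (5S,6Z)-6,7-dimethylnona-6,8-dien-2-yne-1,5-diol
Product: 10 (2Z,5S,6Z)-3-iodo-2,6,7-trimethylnona-2,6,8-triene-1,5-diol, via vinylmagnesium chelate 9 (not isolated)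
Conditions: MeMgBr (5 equiv), CuI (20 mol%), THF, 0 to 45 °C; then I2, −78 to 0 °C
Reagents that add atoms: methylmagnesium bromide C[Mg]Br; iodine (I2) II
Why: A second Duboudin anti-carbomagnesiation puts methyl on C2 and the chelated magnesium (then iodine) on C7 cis to C1, which fixes the later enal geometry (methyl cis to C8).

Step 7
Reactants: 10 (2Z,5S,6Z)-3-iodo-2,6,7-trimethylnona-2,6,8-triene-1,5-diol
Product: 11 C1 mono-TBS ether of 10
Conditions: TBSCl (1.05 equiv), imidazole, CH2Cl2, −20 °C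
Reagents that add atoms: tert-butyldimethylsilyl chloride CC(C)(C)[Si](C)(C)Cl
Why: Kinetic silylation distinguishes the primary allylic alcohol from the hindered secondary C9 alcohol, which must stay free for lactonisation.

Step 8
Reactants: 11 C1 mono-TBS ether of 10
Product: 13 (6S)-4-alkylidene-6-dienyl-oxan-2-one (δ-lactone), via hydroxy ester 12 (not isolated)
Conditions: BrZnCH2CO2Et (3 equiv), Pd2(dba)3 (2.5 mol%), XPhos (10 mol%), THF, 60 °C; then Ti(OiPr)4 (10 mol%), toluene, 60 °C
Reagents that add atoms: (2-ethoxy-2-oxoethyl)zinc bromide CCOC(=O)C[Zn]Br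
Why: Negishi coupling of the Reformatsky reagent with the alkenyl iodide (retention) attaches C6–C5 cis to C1, and titanium-mediated transesterification closes the δ-lactone onto the C9 hydroxyl.

Step 9
Reactants: 13 δ-lactone
Product: 16 (1R,2S,6Z)-6-{1-[tert-butyl(dimethyl)silyl]oxypropan-2-ylidene}-2-ethenyl-2,3-dimethylcyclohex-3-ene-1-carboxylic acid, via silyl ketene acetal 14 (not isolated), via silyl ester 15 (not isolated)
Conditions: LiN(iPr)2 (1.3 equiv), Me3SiCl (1.5 equiv), THF, −78 °C; solvent switch to toluene, 100 °C; then 1 M HCl, THF, 0 °C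
Reagents that add atoms: none
Why: Ireland–Claisen ring contraction of the lactone silyl ketene acetal through the tether-enforced boat transition state forms C6–C11 suprafacially, transferring the C9 configuration to C6 and quaternary C11 (CO2H cis to the C11 methyl because vinyl is the Z substituent) and leaving the C9=C10 ring alkene.

Step 10
Reactants: 16 cyclohexene acid
Product: 17 iodolactone
Conditions: I2 (1.3 equiv), NaHCO3 (3 equiv), MeCN/H2O, 0 °C, dark
Reagents that add atoms: iodine (I2) II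
Why: Iodolactonisation by 5-exo attack of the axial carboxylate on the tertiary C10 end of the iodonium forms the C10–O bond necessarily cis to C6–C5 and sets the carbinol centre, while the tetrasubstituted and vinyl alkenes would need 4-exo, 5-endo or trans-fused closures.

Step 11
Reactants: 17 iodolactone
Product: 18 bridged γ-lactone
Conditions: Bu3SnH (1.3 equiv), AIBN (10 mol%), benzene, 80 °C
Reagents that add atoms: none
Why: Radical chain deiodination removes the C9 iodide without touching any stereocentre.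

Step 12
Reactants: 18 bridged γ-lactone
Product: 19 lactol
Conditions: iBu2AlH (1.2 equiv), CH2Cl2, −78 °C
Reagents that add atoms: none
Why: Partial reduction of a lactone stops at the tetrahedral aluminate at low temperature and gives the lactol.

Step 13
Reactants: 19 lactol
Product: 20 (E)-enoate with free C10 alcohol
Conditions: Ph3P=CHCO2Me (2.5 equiv), toluene, 70 °C
Reagents that add atoms: methyl (triphenylphosphoranylidene)acetate COC(=O)C=P(c1ccccc1)(c1ccccc1)c1ccccc1
Why: Wittig olefination of the open hydroxy-aldehyde form with a stabilised, non-basic ylide adds C4–C3 as the (E)-enoate and releases the C10 tertiary alcohol.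

Step 14
Reactants: 20 (E)-enoate
Product: 21 core ester (saturated methyl ester)
Conditions: [(Ph3P)CuH]6 (0.4 equiv), H2O (3 equiv), benzene, 20 °C
Reagents that add atoms: none
Why: Copper hydride conjugate reduction is chemoselective for the enoate and leaves the vinyl and tetrasubstituted alkenes alone.

Step 15
Reactants: 22 geranyl chloride; 23 3-(trimethylsilyl)prop-2-ynal
Product: 25 rac-(5E)-6,10-dimethyl-1-(trimethylsilyl)undeca-5,9-dien-1-yn-3-ol, via geranylbarium chloride 24 (not isolated)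
Conditions: Ba metal (from BaI2 and lithium biphenylide LiC12H10), THF, −78 °C; 22; then 23, −78 °C
Reagents that add atoms: none
Why: Allylbarium reagents add to aldehydes at the α-carbon with retention of the E alkene (α-selective Barbier-type allylation), giving the linear homoallylic propargylic alcohol.

Step 16
Reactants: 25 racemic propargylic alcohol
Product: 26 (5E)-6,10-dimethyl-1-(trimethylsilyl)undeca-5,9-dien-1-yn-3-one
Conditions: MnO2 (15 equiv), CH2Cl2, 20 °C
Reagents that add atoms: none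
Why: MnO2 oxidises the activated propargylic alcohol under neutral conditions, so the skipped alkene does not move into conjugation.

Step 17
Reactants: 26 ynone
Product: 27 (3S,5E)-6,10-dimethyl-1-(trimethylsilyl)undeca-5,9-dien-1-yn-3-ol
Conditions: Ru[(S,S)-TsNCH(Ph)CH(Ph)NH](p-cymene) (1 mol%), iPrOH, 25 °C
Reagents that add atoms: none
Why: Noyori asymmetric transfer hydrogenation of an alkynyl ketone under base-free conditions sets C16 (S) by catalyst control.

Step 18
Reactants: 27 (3S)-propargylic alcohol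
Product: 28 syn-epoxy alcohol (16S,18R,19R)
Conditions: VO(acac)2 (5 mol%), tBuOOH (1.5 equiv), CH2Cl2, 0 °C
Reagents that add atoms: tert-butyl hydroperoxide CC(C)(C)OO
Why: Hydroxyl-directed vanadium epoxidation of the homoallylic alcohol through a chair-like vanadate transition state (carbinol substituent equatorial, cis-methyl avoiding 1,3-diaxial strain) gives the 1,3-syn epoxide at C18=C19 only, the remote C22=C23 alkene being out of reach.

Step 19
Reactants: 28 syn-epoxy alcohol
Product: 29 inverted (16R) 4-nitrobenzoate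
Conditions: 4-nitrobenzoic acid, PPh3, DIAD, THF, 0 °C
Reagents that add atoms: 4-nitrobenzoic acid OC(=O)c1ccc(cc1)[N+](=O)[O-]
Why: Mitsunobu esterification inverts the propargylic C16 centre by SN2 displacement, converting the syn into the anti relationship.

Step 20
Reactants: 29 inverted 4-nitrobenzoate
Product: 31 (2S,3R,5R)-5-ethynyl-2-methyl-2-(4-methylpent-3-en-1-yl)oxolan-3-ol, via anti-epoxy alcohol 30 (not isolated)
Conditions: K2CO3, MeOH, 20 °C; then camphorsulfonic acid (5 mol%), CH2Cl2, 0 °C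
Reagents that add atoms: none
Why: Methanolysis frees the C16 alcohol and the alkyne, and acid-catalysed 5-endo epoxide opening at the tertiary C19 (inversion there, retention at C16 and C18) closes the tetrahydrofuran with ethynyl, hydroxyl and methyl on one face.

Step 21
Reactants: 31 ethynyl tetrahydrofuran
Product: 33 (2S,3R,5R)-5-[(1E)-1-iodoprop-1-en-2-yl]-2-methyl-2-(4-methylpent-3-en-1-yl)oxolan-3-ol, via vinylalane 32 (not isolated)
Conditions: AlMe3 (4 equiv), Cp2ZrCl2 (0.5 equiv), CH2Cl2, 0 to 20 °C; then I2, THF, −30 °C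
Reagents that add atoms: trimethylaluminium C[Al](C)C; iodine (I2) II
Why: Negishi zirconium-catalysed syn-carboalumination adds methyl to the internal alkyne carbon and aluminium to the terminus, and iodinolysis with retention gives the (E)-iodide.

Step 22
Reactants: 21 core ester; 33 iodoalkenyl tetrahydrofuran
Product: 35 coupled methyl ester, via alkylborane 34 (not isolated)
Conditions: 9-BBN-H (2.5 equiv), THF, 20 °C; then 33, PdCl2(dppf) (10 mol%), AsPh3 (10 mol%), Cs2CO3 (3 equiv), DMF/H2O, 20 °C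
Reagents that add atoms: none
Why: B-alkyl Suzuki–Miyaura coupling: anti-Markovnikov hydroboration of the only monosubstituted alkene, then sp3–sp2 coupling with retention of the E geometry, forms C13–C14.

Step 23
Reactants: 35 coupled methyl ester
Product: 36 C3 primary alcohol (C1 still silylated)
Conditions: LiAlH4 (2 equiv), THF, 0 °C
Reagents that add atoms: none
Why: Hydride reduction of the only carbonyl group gives the 3-hydroxypropyl chain.

Step 24
Reactants: 36 C3 primary alcohol
Product: 37 tetraol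
Conditions: Bu4NF (1.5 equiv), THF, 0 to 20 °C
Reagents that add atoms: none
Why: Fluoride cleaves the single silyl ether and frees the C1 allylic alcohol.

Step 25
Reactants: 37 tetraol
Product: 38 target CNP0155390.1
Conditions: MnO2 (25 equiv), CH2Cl2, 20 °C
Reagents that add atoms: none
Why: MnO2 oxidises only the allylic C1 alcohol (not the saturated primary, secondary or tertiary ones) to the Z-enal without double-bond isomerisation.

**Compound list**
1 | but-2-yn-1-ol | CC#CCO | starting material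
2 | 3,4-dimethyl-2,5-dihydro-1,2-oxamagnesole (chelated alkenylmagnesium alkoxide) | CC1=C(C)[Mg]OC1 | intermediate
3 | (2Z)-3-iodo-2-methylbut-2-en-1-ol | OC/C(C)=C(I)/C | intermediate
4 | (2Z)-2,3-dimethylpenta-2,4-dien-1-ol | OC/C(C)=C(C=C)/C | intermediate
5 | (2Z)-2,3-dimethylpenta-2,4-dienal | O=C/C(C)=C(C=C)/C | intermediate
6 | (4S,5Z)-5,6-dimethylocta-5,7-dien-1-yn-4-ol | C#CC[C@H](O)/C(C)=C(C=C)/C | intermediate
7 | bis(bromomagnesium) alkoxide-acetylide of 6 | Br[Mg]C#CC[C@H](O[Mg]Br)/C(C)=C(C=C)/C | intermediate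
8 | (5S,6Z)-6,7-dimethylnona-6,8-dien-2-yne-1,5-diol | OCC#CC[C@H](O)/C(C)=C(C=C)/C | intermediate
9 | oxamagnesole chelate from 8 (Mg on C7, ring through the C1 oxygen, C9–OMgBr) | CC1=C(C[C@H](O[Mg]Br)/C(C)=C(C=C)/C)[Mg]OC1 | intermediate
10 | (2Z,5S,6Z)-3-iodo-2,6,7-trimethylnona-2,6,8-triene-1,5-diol | OC/C(C)=C(I)/C[C@H](O)/C(C)=C(C=C)/C | intermediate
11 | (2Z,5S,6Z)-1-[tert-butyl(dimethyl)silyl]oxy-3-iodo-2,6,7-trimethylnona-2,6,8-trien-5-ol | CC(C)(C)[Si](C)(C)OC/C(C)=C(I)/C[C@H](O)/C(C)=C(C=C)/C | intermediate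
12 | ethyl (3Z,5S,6Z)-3-{1-[tert-butyl(dimethyl)silyl]oxypropan-2-ylidene}-5-hydroxy-6,7-dimethylnona-6,8-dienoate | CCOC(=O)C/C(=C(/C)CO[Si](C)(C)C(C)(C)C)C[C@H](O)/C(C)=C(C=C)/C | intermediate
13 | (6S)-4-{(Z)-1-[tert-butyl(dimethyl)silyl]oxypropan-2-ylidene}-6-[(2Z)-3-methylpenta-2,4-dien-2-yl]oxan-2-one | O=C1C/C(=C(/C)CO[Si](C)(C)C(C)(C)C)C[C@H](O1)/C(C)=C(C=C)/C | intermediate
14 | trimethylsilyl ketene acetal of 13 (C5=C6 enol ether) | C[Si](C)(C)OC1=C/C(=C(/C)CO[Si](C)(C)C(C)(C)C)C[C@H](O1)/C(C)=C(C=C)/C | intermediate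
15 | trimethylsilyl ester of acid 16 | C=C[C@@]2(C)[C@H](C(=O)O[Si](C)(C)C)/C(=C(/C)CO[Si](C)(C)C(C)(C)C)CC=C2C | intermediate
16 | (1R,2S,6Z)-6-{1-[tert-butyl(dimethyl)silyl]oxypropan-2-ylidene}-2-ethenyl-2,3-dimethylcyclohex-3-ene-1-carboxylic acid (CO2H cis to the C11 methyl) | C=C[C@@]2(C)[C@H](C(=O)O)/C(=C(/C)CO[Si](C)(C)C(C)(C)C)CC=C2C | intermediate
17 | iodolactone: γ-lactone from the C6 carboxyl to C10, C9 iodide trans to the lactone oxygen; C6, C10, C11 arranged as in the target | C=C[C@@]2(C)[C@H](C3=O)/C(=C(/C)CO[Si](C)(C)C(C)(C)C)C[C@@H](I)[C@]2(C)O3 | intermediate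
18 | bridged γ-lactone (C5 carbonyl on C6, lactone oxygen on C10, both cis to the C11 methyl; C11 vinyl; Z-alkylidene at C7 with CH2OTBS cis to C6) | C=C[C@@]2(C)[C@H](C3=O)/C(=C(/C)CO[Si](C)(C)C(C)(C)C)CC[C@]2(C)O3 | intermediate
19 | lactol of 18 (C5 hemiacetal, anomer mixture) | C=C[C@@]2(C)[C@H](C3O)/C(=C(/C)CO[Si](C)(C)C(C)(C)C)CC[C@]2(C)O3 | intermediate
20 | methyl (2E)-3-[ring C6]prop-2-enoate: 2-ethenyl-3-hydroxy-2,3-dimethyl-6-(Z-silyloxypropan-2-ylidene)cyclohexyl acrylate, ring centres as in the target | C=C[C@@]2(C)[C@H](/C=C/C(=O)OC)/C(=C(/C)CO[Si](C)(C)C(C)(C)C)CC[C@]2(C)O | intermediate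
21 | core ester: methyl 3-[2-ethenyl-3-hydroxy-2,3-dimethyl-6-{(Z)-1-[tert-butyl(dimethyl)silyl]oxypropan-2-ylidene}cyclohexyl]propanoate, C6, C10, C11 arranged as in the target | C=C[C@@]2(C)[C@H](CCC(=O)OC)/C(=C(/C)CO[Si](C)(C)C(C)(C)C)CC[C@]2(C)O | intermediate
22 | geranyl chloride, (2E)-1-chloro-3,7-dimethylocta-2,6-diene | CC(C)=CCC/C(C)=C/CCl | starting material
23 | 3-(trimethylsilyl)prop-2-ynal | O=CC#C[Si](C)(C)C | starting material
24 | geranylbarium chloride | CC(C)=CCC/C(C)=C/C[Ba]Cl | intermediate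
25 | rac-(5E)-6,10-dimethyl-1-(trimethylsilyl)undeca-5,9-dien-1-yn-3-ol | CC(C)=CCC/C(C)=C/CC(O)C#C[Si](C)(C)C | intermediate
26 | (5E)-6,10-dimethyl-1-(trimethylsilyl)undeca-5,9-dien-1-yn-3-one | CC(C)=CCC/C(C)=C/CC(=O)C#C[Si](C)(C)C | intermediate
27 | (3S,5E)-6,10-dimethyl-1-(trimethylsilyl)undeca-5,9-dien-1-yn-3-ol | CC(C)=CCC/C(C)=C/C[C@H](O)C#C[Si](C)(C)C | intermediate
28 | (2S)-1-[(2R,3R)-3-methyl-3-(4-methylpent-3-en-1-yl)oxiran-2-yl]-4-(trimethylsilyl)but-3-yn-2-ol | CC(C)=CCC[C@@]1(C)O[C@@H]1C[C@H](O)C#C[Si](C)(C)C | intermediate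
29 | (2R)-1-[(2R,3R)-3-methyl-3-(4-methylpent-3-en-1-yl)oxiran-2-yl]-4-(trimethylsilyl)but-3-yn-2-yl 4-nitrobenzoate | CC(C)=CCC[C@@]1(C)O[C@@H]1C[C@@H](OC(=O)c2ccc(cc2)[N+](=O)[O-])C#C[Si](C)(C)C | intermediate
30 | (2R)-1-[(2R,3R)-3-methyl-3-(4-methylpent-3-en-1-yl)oxiran-2-yl]but-3-yn-2-ol | CC(C)=CCC[C@@]1(C)O[C@@H]1C[C@@H](O)C#C | intermediate
31 | (2S,3R,5R)-5-ethynyl-2-methyl-2-(4-methylpent-3-en-1-yl)oxolan-3-ol | CC(C)=CCC[C@]1(C)O[C@@H](C#C)C[C@H]1O | intermediate
32 | (E)-alkenyl(dimethyl)alane of 31, O-aluminated | CC(C)=CCC[C@]1(C)O[C@@H](/C(C)=C/[Al](C)C)C[C@H]1O[Al](C)C | intermediate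
33 | (2S,3R,5R)-5-[(1E)-1-iodoprop-1-en-2-yl]-2-methyl-2-(4-methylpent-3-en-1-yl)oxolan-3-ol | CC(C)=CCC[C@]1(C)O[C@@H](/C(C)=C/I)C[C@H]1O | intermediate
34 | B-alkyl-9-borabicyclo[3.3.1]nonane from 21 (boron on C13) | C1CC2CCCC(C1)B2CC[C@@]3(C)[C@H](CCC(=O)OC)/C(=C(/C)CO[Si](C)(C)C(C)(C)C)CC[C@]3(C)O | intermediate
35 | coupled methyl ester (target skeleton; C3 as CO2Me, C1 as CH2OTBS) | CC(C)=CCC[C@]1(C)O[C@@H](/C(C)=C/CC[C@@]2(C)[C@H](CCC(=O)OC)/C(=C(/C)CO[Si](C)(C)C(C)(C)C)CC[C@]2(C)O)C[C@H]1O | intermediate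
36 | C3 alcohol (C1 as CH2OTBS) | CC(C)=CCC[C@]1(C)O[C@@H](/C(C)=C/CC[C@@]2(C)[C@H](CCCO)/C(=C(/C)CO[Si](C)(C)C(C)(C)C)CC[C@]2(C)O)C[C@H]1O | intermediate
37 | tetraol (C1 allylic alcohol) | CC(C)=CCC[C@]1(C)O[C@@H](/C(C)=C/CC[C@@]2(C)[C@H](CCCO)/C(=C(/C)CO)CC[C@]2(C)O)C[C@H]1O | intermediate
38 | CNP0155390.1 | CC(C)=CCC[C@]1(C)O[C@@H](/C(C)=C/CC[C@@]2(C)[C@H](CCCO)/C(=C(/C)C=O)CC[C@]2(C)O)C[C@H]1O | target

**Totals and risks**
Total step count: 25. Longest linear sequence: 18 (steps 1–14, then 22–25); the tetrahydrofuran branch is 7 steps (15–21).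

Step 9 (Claisen ring contraction). The silyl ketene acetal may eliminate the allylic silyloxy group or fail to reach the boat transition state against the tetrasubstituted alkene. The fallback sets out from lactone 13 and comes back at acid 16. The lithium enolate of 13 (LiN(SiMe3)2, THF, −78 °C) is treated with Pd(PPh3)4. Zerovalent palladium ionises the allylic C9–O bond, and the tethered ene-diolate alkylates the π-allyl terminus C11 (six- versus four-membered ring), an intramolecular Tsuji–Trost alkylation that gives 16 on acidification. The C6/C11 ratio would have to be established, and no new compound arises on this way (F0).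

Step 18 (directed epoxidation). The syn:anti ratio may be poor, or syn-epoxy alcohol 28 may close early to the C16-epimeric tetrahydrofuran. The fallback sets out from 27 and comes back at 30. Mitsunobu inversion is done first and gives (3R,5E)-6,10-dimethyl-1-(trimethylsilyl)undeca-5,9-dien-1-yn-3-yl 4-nitrobenzoate F2. K2CO3 in MeOH then gives (3R,5E)-6,10-dimethylundeca-5,9-dien-1-yn-3-ol F3. The epoxide is then set by catalyst control instead of substrate control (VO(OiPr)3 with a chiral bis-hydroxamic acid, cumene hydroperoxide), with the catalyst chosen for the (18R,19R) face, to give 30. Any spontaneous 5-endo closure is now harmless because it leads to 31.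

Step 8 (Negishi coupling of the hindered iodide). The tetrasubstituted iodide may not couple intermolecularly with the zinc enolate. The fallback sets out from 11 and comes back at 13. The free C9 hydroxyl is acylated with bromoacetyl bromide (pyridine, CH2Cl2, 0 °C) to give (2Z,5S,6Z)-1-[tert-butyl(dimethyl)silyl]oxy-3-iodo-2,6,7-trimethylnona-2,6,8-trien-5-yl bromoacetate F1. Zinc insertion (activated Zn, THF) gives the tethered Reformatsky reagent, and Pd(PPh3)4 closes the δ-lactone by intramolecular 6-exo Negishi coupling to 13.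

**Further compounds**
F1 | step 8 | (2Z,5S,6Z)-1-[tert-butyl(dimethyl)silyl]oxy-3-iodo-2,6,7-trimethylnona-2,6,8-trien-5-yl bromoacetate | CC(C)(C)[Si](C)(C)OC/C(C)=C(I)/C[C@H](OC(=O)CBr)/C(C)=C(C=C)/C
F0 | step 9 | none | none
F2 | step 18 | (3R,5E)-6,10-dimethyl-1-(trimethylsilyl)undeca-5,9-dien-1-yn-3-yl 4-nitrobenzoate | CC(C)=CCC/C(C)=C/C[C@@H](OC(=O)c1ccc(cc1)[N+](=O)[O-])C#C[Si](C)(C)C
F3 | step 18 | (3R,5E)-6,10-dimethylundeca-5,9-dien-1-yn-3-ol | CC(C)=CCC/C(C)=C/C[C@@H](O)C#C
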